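**Plan** (numbering used: C1 angular-methyl carbon, C4 isopropyl carbinol, C5 ring-fusion CH, C6 ester carbon, C8/C9 diol carbons; ring A = cyclopentane, ring B = cycloheptane)
Retrosynthesis: after the phenol benzyl group, the C8–C9 bond of ring B is cut as a pinacol; this is possible because the tertiary C8–OH and secondary C9–OH are cis-vicinal and lie on the α face with the C6 oxygen, opposite the axial C1 methyl group.
The C9 aldehyde and C8 methyl ketone go back to an allyl group on C1 and a methallyl group on C7; then the ester C–O, C4–isopropyl, C5–C6 (aldol) and C1–CH3 bonds are cut, leaving 3-allylcyclopentenone.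
Forward: ring A is present from the start; the chain is joined in the order C1–CH3 (conjugate addition), C5–C6 (aldol), C4–isopropyl, ester; one ozonolysis unveils both carbonyls and the SmI2 pinacol closes ring B last.
Stereochemistry: C1 from the chiral copper catalyst; C5 and C6 from an anti aldol trans to the allyl group; C4 from addition anti to the C5 side chain; C8 and C9 from the samarium-bridged cyclisation under control of the axial C1 methyl group.

Key step: step 8

Assumption: the antipode of the chiral phosphinamine ligand in step 2 is the one that delivers methyl to the enone face giving the (R)-configured quaternary centre; the other antipode would give the mirror-image series.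

Step 1
Reactants: 1 3-ethoxycyclopent-2-en-1-one
Product: 3 3-(prop-2-en-1-yl)cyclopent-2-en-1-one, via tertiary allylic alcohol 2 (not isolated)
Conditions: allylMgBr (1.2 equiv), THF, 0 °C; then 1 M HCl, 0 °C
Reagents that add atoms: allylmagnesium bromide, C=CC[Mg]Br; water, O
Why: Stork–Danheiser sequence, in which 1,2-addition of the Grignard reagent to the vinylogous ester and acid-mediated loss of ethanol from the adduct transpose the carbonyl and should give the 3-substituted enone, with no stereocentre formed.

Step 2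
Reactants: 3 3-(prop-2-en-1-yl)cyclopent-2-en-1-one
Product: 5 trimethyl{[(3R)-3-methyl-3-(prop-2-en-1-yl)cyclopent-1-en-1-yl]oxy}silane, via dimethylaluminium enolate 4 (not isolated)
Conditions: Me3Al (1.5 equiv), CuTC (copper thiophene-2-carboxylate, monovalent copper, 2 mol %), chiral phosphinamine Ph2P–N[CH(CH3)Ph]2 (one antipode, 4 mol %), Et2O, −30 °C; then TMSOTf (1.5 equiv), THF, −30 → 0 °C; non-aqueous work-up
Reagents that add atoms: trimethylaluminium, C[Al](C)C; trimethylsilyl trifluoromethanesulfonate, C[Si](C)(C)OS(=O)(=O)C(F)(F)F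
Why: copper-catalysed asymmetric conjugate addition of a trialkylaluminium to a β-substituted cyclopentenone should create the quaternary C1 with the face chosen by the chiral ligand on copper, and O-silylation of the aluminium enolate fixes the enolate towards C5, the hindered α-carbon that a later deprotonation could not reach.

Step 3
Reactants: 6 3-methylbut-3-en-1-ol
Product: 7 3-methylbut-3-enal
Conditions: Dess–Martin periodinane (1.1 equiv), CH2Cl2, 0 °C → rt; filtered cold and used at once as a solution
Reagents that add atoms: none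
Why: Dess–Martin oxidation of a primary alcohol under near-neutral conditions, chosen because the β,γ-unsaturated aldehyde isomerises to the conjugated enal with acid or base; no stereocentre is formed.

Step 4
Reactants: 5 trimethyl{[(3R)-3-methyl-3-(prop-2-en-1-yl)cyclopent-1-en-1-yl]oxy}silane; 7 3-methylbut-3-enal
Product: 9 (2S,3R)-2-[(1S)-1-hydroxy-3-methylbut-3-en-1-yl]-3-methyl-3-(prop-2-en-1-yl)cyclopentan-1-one, via lithium enolate 8 (not isolated)
Conditions: MeLi (1.05 equiv), THF, 0 °C; then 7 (1.3 equiv), −78 °C, short contact; aq NH4Cl at −78 °C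
Reagents that add atoms: none
Why: regiospecific enolate generation from the silyl enol ether with methyllithium and kinetic aldol addition through a Zimmerman–Traxler chair, in which the ring-locked E-enolate should give the anti C5/C6 relationship and the aldehyde should approach C5 on the face opposite the larger allyl group at C1, that is cis to the methyl group.

Step 5
Reactants: 9 (2S,3R)-2-[(1S)-1-hydroxy-3-methylbut-3-en-1-yl]-3-methyl-3-(prop-2-en-1-yl)cyclopentan-1-one
Product: 10 (1R,2S,3R)-2-[(1S)-1-hydroxy-3-methylbut-3-en-1-yl]-3-methyl-1-(propan-2-yl)-3-(prop-2-en-1-yl)cyclopentan-1-ol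
Conditions: iPrMgCl (3 equiv), anhydrous CeCl3 (3 equiv), THF, −78 → −20 °C; aq NH4Cl
Reagents that add atoms: isopropylmagnesium chloride, CC(C)[Mg]Cl
Why: organocerium 1,2-addition, which suppresses enolisation, reduction and retro-aldol cleavage, to the metal-chelated β-hydroxy ketone, where the nucleophile should enter on the α face anti to the C5 side chain so that the new C4 hydroxyl is cis to C6.

Step 6
Reactants: 10 (1R,2S,3R)-2-[(1S)-1-hydroxy-3-methylbut-3-en-1-yl]-3-methyl-1-(propan-2-yl)-3-(prop-2-en-1-yl)cyclopentan-1-ol; 11 4-(benzyloxy)benzoyl chloride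
Product: 12 (1S)-1-[(1S,2R,5R)-2-hydroxy-5-methyl-2-(propan-2-yl)-5-(prop-2-en-1-yl)cyclopentyl]-3-methylbut-3-en-1-yl 4-(benzyloxy)benzoate
Conditions: Et3N (2 equiv), DMAP (0.5 equiv), CH2Cl2, 0 °C → rt
Reagents that add atoms: none
Why: DMAP-catalysed acylation with an aroyl chloride should be selective for the secondary C6 hydroxyl because the tertiary C4 hydroxyl is too hindered to react; no stereocentre changes.

Step 7
Reactants: 12 (1S)-1-[(1S,2R,5R)-2-hydroxy-5-methyl-2-(propan-2-yl)-5-(prop-2-en-1-yl)cyclopentyl]-3-methylbut-3-en-1-yl 4-(benzyloxy)benzoate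
Product: 14 (1S)-1-[(1S,2R,5R)-2-hydroxy-5-methyl-5-(2-oxoethyl)-2-(propan-2-yl)cyclopentyl]-3-oxobutyl 4-(benzyloxy)benzoate, via bis-ozonide 13 (not isolated)
Conditions: O3, CH2Cl2, −78 °C, Sudan red end-point; PPh3 (2.5 equiv), −78 °C → rt; used without base contact
Reagents that add atoms: ozone, [O-][O+]=O
Why: ozonolysis with reductive work-up should cleave both terminal alkenes, which react far faster than the ester-deactivated arene, and so unveil at once the C9 aldehyde from the allyl group and the C8 methyl ketone from the methallyl group; no stereocentre changes.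

Step 8
Reactants: 14 (1S)-1-[(1S,2R,5R)-2-hydroxy-5-methyl-5-(2-oxoethyl)-2-(propan-2-yl)cyclopentyl]-3-oxobutyl 4-(benzyloxy)benzoate
Product: 15 (3R,3aS,4S,6R,7S,8aR)-3,6,7-trihydroxy-6,8a-dimethyl-3-(propan-2-yl)decahydroazulen-4-yl 4-(benzyloxy)benzoate
Conditions: SmI2 (0.1 M in THF, 3 equiv), tBuOH (2 equiv), THF, −78 → 0 °C, 14 added slowly to high dilution; aqueous potassium sodium tartrate
Reagents that add atoms: none
Why: Intramolecular ketone–aldehyde pinacol coupling, in which SmI2 reduces the more easily reduced C9 aldehyde to a ketyl that adds to the C8 carbonyl held on the same trivalent samarium centre, and a second electron and protonation give the diol. The closest known reaction type is the SmI2-mediated pinacol cyclisation of keto-aldehydes to cis-cycloalkane-1,2-diols and its extension to seven- and eight-membered rings. Ring B is closed by the C8–C9 bond in a 7-exo-trig addition of the C9 ketyl to the C8 carbonyl carbon. C9 is controlled by the axial angular methyl group at C1, which should force the bulky samarium-bound oxygen into the equatorial α position, and C8 by the samarium bridge between the two oxygens, which should place the C8 oxygen cis to it (α) and the methyl group β, with the trans ring fusion and the equatorial C6 ester fixing the chair-like transition state. The step needs intramolecular coupling to outrun aldehyde dimerisation and simple reduction; in the substrate the trans-disposed side chains on ring A hold the two carbonyls within reach, only the aldehyde is reduced at −78 °C, and the aryl ester and benzyl ether are inert to SmI2 without HMPA.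

Step 9
Reactants: 15 (3R,3aS,4S,6R,7S,8aR)-3,6,7-trihydroxy-6,8a-dimethyl-3-(propan-2-yl)decahydroazulen-4-yl 4-(benzyloxy)benzoate
Product: 16 (3R,3aS,4S,6R,7S,8aR)-3,6,7-trihydroxy-6,8a-dimethyl-3-(propan-2-yl)decahydroazulen-4-yl 4-hydroxybenzoate
Conditions: H2 (1 atm), 10 % Pd/C, EtOAc, rt
Reagents that add atoms: none
Why: hydrogenolysis of the aryl benzyl ether over palladium on carbon should free the phenol while the ester, the alcohols and the saturated skeleton are untouched; no stereocentre changes.

**Compound list**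
1 | 3-ethoxycyclopent-2-en-1-one | CCOC1=CC(=O)CC1 | starting material
2 | 3-ethoxy-1-(prop-2-en-1-yl)cyclopent-2-en-1-ol (racemic, not isolated) | CCOC1=CC(O)(CC=C)CC1 | intermediate
3 | 3-(prop-2-en-1-yl)cyclopent-2-en-1-one | C=CCC1=CC(=O)CC1 | intermediate
4 | dimethylaluminium (3R)-3-methyl-3-(prop-2-en-1-yl)cyclopent-1-en-1-olate (not isolated) | C[Al](C)OC1=C[C@@](C)(CC=C)CC1 | intermediate
5 | trimethyl{[(3R)-3-methyl-3-(prop-2-en-1-yl)cyclopent-1-en-1-yl]oxy}silane | C[Si](C)(C)OC1=C[C@@](C)(CC=C)CC1 | intermediate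
6 | 3-methylbut-3-en-1-ol | CC(=C)CCO | starting material
7 | 3-methylbut-3-enal | CC(=C)CC=O | intermediate
8 | lithium (3R)-3-methyl-3-(prop-2-en-1-yl)cyclopent-1-en-1-olate (not isolated) | [Li]OC1=C[C@@](C)(CC=C)CC1 | intermediate
9 | (2S,3R)-2-[(1S)-1-hydroxy-3-methylbut-3-en-1-yl]-3-methyl-3-(prop-2-en-1-yl)cyclopentan-1-one | O=C1CC[C@](C)(CC=C)[C@H]1[C@@H](O)CC(C)=C | intermediate
10 | (1R,2S,3R)-2-[(1S)-1-hydroxy-3-methylbut-3-en-1-yl]-3-methyl-1-(propan-2-yl)-3-(prop-2-en-1-yl)cyclopentan-1-ol | CC(C)[C@]1(O)CC[C@](C)(CC=C)[C@H]1[C@@H](O)CC(C)=C | intermediate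
11 | 4-(benzyloxy)benzoyl chloride | O=C(Cl)c1ccc(OCc2ccccc2)cc1 | starting material
12 | (1S)-1-[(1S,2R,5R)-2-hydroxy-5-methyl-2-(propan-2-yl)-5-(prop-2-en-1-yl)cyclopentyl]-3-methylbut-3-en-1-yl 4-(benzyloxy)benzoate | CC(C)[C@]1(O)CC[C@](C)(CC=C)[C@H]1[C@@H](OC(=O)c3ccc(OCc4ccccc4)cc3)CC(C)=C | intermediate
13 | (1S)-1-[(1S,2R,5R)-2-hydroxy-5-methyl-2-(propan-2-yl)-5-(1,2,4-trioxolan-3-ylmethyl)cyclopentyl]-2-(3-methyl-1,2,4-trioxolan-3-yl)ethyl 4-(benzyloxy)benzoate (bis-ozonide, epimers at the trioxolane carbons, not isolated) | CC(C)[C@]1(O)CC[C@](C)(CC2OCOO2)[C@H]1[C@@H](OC(=O)c3ccc(OCc4ccccc4)cc3)CC5(C)OCOO5 | intermediate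
14 | (1S)-1-[(1S,2R,5R)-2-hydroxy-5-methyl-5-(2-oxoethyl)-2-(propan-2-yl)cyclopentyl]-3-oxobutyl 4-(benzyloxy)benzoate | CC(C)[C@]1(O)CC[C@](C)(CC=O)[C@H]1[C@@H](OC(=O)c3ccc(OCc4ccccc4)cc3)CC(C)=O | intermediate
15 | (3R,3aS,4S,6R,7S,8aR)-3,6,7-trihydroxy-6,8a-dimethyl-3-(propan-2-yl)decahydroazulen-4-yl 4-(benzyloxy)benzoate | CC(C)[C@]1(O)CC[C@]2(C)C[C@H](O)[C@](C)(O)C[C@H](OC(=O)c3ccc(OCc4ccccc4)cc3)[C@H]21 | intermediate
16 | (3R,3aS,4S,6R,7S,8aR)-3,6,7-trihydroxy-6,8a-dimethyl-3-(propan-2-yl)decahydroazulen-4-yl 4-hydroxybenzoate | CC(C)[C@]1(O)CC[C@]2(C)C[C@H](O)[C@](C)(O)C[C@H](OC(=O)c3ccc(O)cc3)[C@H]21 | target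

Total step count: 9
Longest linear sequence: 8 steps (steps 1, 2, 4, 5, 6, 7, 8, 9; step 3 makes the aldehyde partner)

**Steps most likely to fail**

Step 8. Aldehyde homocoupling or simple reduction may outrun closure of the seven-membered ring, and the diol may form trans or on the β face. The fallback sets out from 12. Ring-closing metathesis with the second-generation Grubbs catalyst (CH2Cl2, 40 °C) should give the cycloheptene (3R,3aS,4S,8aR)-3-hydroxy-6,8a-dimethyl-3-(propan-2-yl)-1,2,3,3a,4,5,8,8a-octahydroazulen-4-yl 4-(benzyloxy)benzoate F1. Dihydroxylation with catalytic OsO4 and N-methylmorpholine N-oxide (acetone/water) should then occur on the α face, opposite the axial C1 methyl group, and return to the route at 15.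

Step 4. The basic enolate may deprotonate the β,γ-unsaturated aldehyde (isomerisation to the conjugated enal), and facial or syn/anti selectivity may be poor. The fallback sets out from 5 and rejoins at 10, so it also replaces step 5.
- TMSOTf-catalysed reaction of 5 with trimethyl orthoformate (CH2Cl2, −78 °C) should give the β-keto acetal (2S,3R)-2-(dimethoxymethyl)-3-methyl-3-(prop-2-en-1-yl)cyclopentan-1-one F2; its C5 centre can be equilibrated trans to the allyl group.
- iPrMgCl/CeCl3 should add anti to the acetal to give (1R,2R,3R)-2-(dimethoxymethyl)-3-methyl-1-(propan-2-yl)-3-(prop-2-en-1-yl)cyclopentan-1-ol F3.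
- Mild acetal hydrolysis (pyridinium tosylate, acetone/water) should give (1R,2R,5R)-2-hydroxy-5-methyl-2-(propan-2-yl)-5-(prop-2-en-1-yl)cyclopentane-1-carbaldehyde F4.
- Chelation-controlled methallylation with tributyl(2-methylprop-2-en-1-yl)stannane and MgBr2·OEt2 (CH2Cl2, −78 °C) should attack the magnesium-bridged aldehyde on the face away from the angular methyl group and give 10.

Step 2. Face selectivity of the copper-catalysed methyl transfer may be insufficient on an enone carrying a skipped alkene, or the regiodefined enolate may be lost on trapping. The fallback sets out from 3. Me2CuLi with Me3SiCl (THF, −78 °C) should give racemic trimethyl{[3-methyl-3-(prop-2-en-1-yl)cyclopent-1-en-1-yl]oxy}silane F5. This is taken through step 4 by way of racemic lithium 3-methyl-3-(prop-2-en-1-yl)cyclopent-1-en-1-olate F6. The racemic aldol is separated by preparative chromatography on a chiral stationary phase into 9 and its mirror image (2R,3S)-2-[(1R)-1-hydroxy-3-methylbut-3-en-1-yl]-3-methyl-3-(prop-2-en-1-yl)cyclopentan-1-one F7, which is discarded; the route is rejoined at 9.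

Further compounds
F1 | step 8 | (3R,3aS,4S,8aR)-3-hydroxy-6,8a-dimethyl-3-(propan-2-yl)-1,2,3,3a,4,5,8,8a-octahydroazulen-4-yl 4-(benzyloxy)benzoate | CC(C)[C@]1(O)CC[C@]2(C)CC=C(C)C[C@H](OC(=O)c3ccc(OCc4ccccc4)cc3)[C@H]21
F2 | step 4 | (2S,3R)-2-(dimethoxymethyl)-3-methyl-3-(prop-2-en-1-yl)cyclopentan-1-one | O=C1CC[C@](C)(CC=C)[C@H]1C(OC)OC
F3 | step 4 | (1R,2R,3R)-2-(dimethoxymethyl)-3-methyl-1-(propan-2-yl)-3-(prop-2-en-1-yl)cyclopentan-1-ol | CC(C)[C@]1(O)CC[C@](C)(CC=C)[C@H]1C(OC)OC
F4 | step 4 | (1R,2R,5R)-2-hydroxy-5-methyl-2-(propan-2-yl)-5-(prop-2-en-1-yl)cyclopentane-1-carbaldehyde | CC(C)[C@]1(O)CC[C@](C)(CC=C)[C@H]1C=O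
F5 | step 2 | racemic trimethyl{[3-methyl-3-(prop-2-en-1-yl)cyclopent-1-en-1-yl]oxy}silane | C[Si](C)(C)OC1=CC(C)(CC=C)CC1
F6 | step 2 | racemic lithium 3-methyl-3-(prop-2-en-1-yl)cyclopent-1-en-1-olate | [Li]OC1=CC(C)(CC=C)CC1
F7 | step 2 | (2R,3S)-2-[(1R)-1-hydroxy-3-methylbut-3-en-1-yl]-3-methyl-3-(prop-2-en-1-yl)cyclopentan-1-one | O=C1CC[C@@](C)(CC=C)[C@@H]1[C@H](O)CC(C)=C
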